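## Analysis of the target

The target 25 (CNP0462207.1) is a drimane: a trans-fused decalin in which ring A (C1–C5, C10) carries a geminal dimethyl group at C4 and ring B (C5–C10) carries the angular methyl at C10, carboxylic acids C12 on C8 and C11 on C9, and a (2E,4E,6E)-octa-2,4,6-trienoate on the oxygen at C6. Ring B holds five contiguous stereocentres, (5S,6R,8S,9S,10S). H5 is α, while the C6 acyloxy group, both carboxyls and the C10 methyl are β, so all four ring B hydrogens (H5, H6, H8, H9) lie on the α face. In the chair the C6 oxygen, C12 and the C10 methyl are syn-triaxial and only C11 is equatorial. The C8 configuration is therefore the less stable one, and C9 has no dependable thermodynamic preference, so both have to be set kinetically. The sensitive groups are the trienoate (hydrogenation, nucleophiles, strong base, light), the C8–H next to a carbonyl, and the 6β-oxygen/C12 pair, which closes readily to a γ-lactone. The hard points are the quaternary C10 wedged between C4 and C9, the crowded β face, and the release of two hindered acids at the end beside a third ester. The strategy rests on the segment C7–C8(C12)–C9(C11)–C10 next to oxygenated C6. Two adjacent carboxyl-bearing carbons between a methylene and the quaternary carbon are what an acetylenedicarboxylate unit leaves after adding across a C7=C6(O)–C5=C10 diene. Once C10 is fixed, every other centre can be set by delivering hydrogen to the α face, anti to the C10 methyl.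

## Retrosynthetic reasoning

**25 ⇒ 24.** The two O–allyl bonds are cut last. The acids must be freed under conditions that spare the trienoate, the axial C8 centre and the C6 ester. Cleavage of allyl esters by zerovalent palladium is neutral, whereas the methyl esters carried through the ring construction could not be removed selectively.

**24 ⇒ 19 + 23.** The C6 O–acyl bond is cut. The trienoate is introduced late because it would not survive the hydrogenation, hydride and hydroxide steps before it. Acid chloride 23 comes from acid 22, whose C2=C3 bond is cut back to dienal 20 and malonic acid 21.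

**19 ⇒ 17.** The allyl esters are traced to lactone 17 (O6–C12 reconnected, C11 as methyl ester). A 6β-hydroxy-8β-ester closes to this lactone in any case, and the lactone is turned to advantage. C8 is a bridgehead there and cannot enolise while the hindered C11 ester is saponified. The resulting dicarboxylate 18 is alkylated on oxygen, so the ester exchange needs neither acid nor attack at a hindered carbonyl.

**17 ⇒ 15 ⇒ 14.** The C6–H bond (via 16) and the C7–H/C8–H bonds are cut. Forward, hydride must reach the C6 ketone of 15 from the α face, and hydrogen must add to the C7=C8 bond of enone 14 from the α face to give the axial 8β-ester. Both are the face opposite the C10 methyl.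

**14 ⇒ 12.** The C5–H and C9–H bonds are cut. Hydrolysis of the silyl enol ether in 12 must protonate C5 from the α face (via 13). The alkene must then move from C8=C9 to C7=C8 with the proton delivered to C9 from the α face. This is done under acid, with kinetic control, because equilibration with base would be expected to drift toward the 9α-ester (allylic 1,2-strain with the C8 ester).

**12 ⇒ 4 + 10.** C7–C8 and C9–C10 are cut, the key disconnection. It removes ring B, the quaternary centre and both carboxyl carbons at once and leaves C6 at ketone level. Forward, diene 4 must add to the sulfinylmaleate 10 under a zinc Lewis acid, and the sulfinyl group must then leave by syn-elimination from adduct 11. The sulfoxide is the only source of absolute configuration.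

**4 ⇒ 3 ⇒ 2 ⇒ 1.** The Si–O bond, then the carbinol oxidation level, then the C6–C7 bond are cut. The diene comes from β-cyclocitral 1 by methyl addition, oxidation and silyl enol ether formation at the only accessible α-position.

**10 ⇒ 8 + 9; 8 ⇒ 5 + 6.** The C2=C3 bond of 10 is cut to sulfinylacetate 8 and glyoxylate 9, and the S–C bond of 8 to menthyl sulfinate 5 and the enolate 7 of methyl acetate 6. Adding an arenethiol to an alkyne diester and oxidising asymmetrically looks shorter but was not taken. Anti-addition gives mainly the fumarate-type geometry, which cannot eliminate toward H9, and enantioselective oxidation of an electron-poor vinyl sulfide is unreliable. Displacement at the sulfur of crystalline 5 fixes the configuration with certainty, and either antipode of 5 can be bought.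

## Alternatives that were turned down

**Alternative 1:** The C4–C5 and C9–C10 bonds are cut back to acyclic (2E,6E)-farnesyl diphosphate A1. Forward, a terpene cyclase that is started by protonation folds A1, closes rings A and B and releases drimenol A2.
- For: one enzymatic step builds the whole bicycle with C5, C9 and C10 in the natural absolute configuration, without protecting groups. On absolute control and on C9 it is stronger than the chosen route, and the C7=C8 alkene of A2 is well placed for α-face hydrogenation and for allylic oxidation at C6.
- Against: A2 has C11 as an alcohol, C12 as a methyl group and no oxygen at C6. C12 must be raised three oxidation levels and C11 two, and C6 needs an allylic oxidation that competes with oxidation at C12 and C9. That is probably ten or more redox and protection steps, in addition to producing the enzyme and supplying A1.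
- Comparison: the chosen strategy delivers C11 and C12 at acid level and C6 at ketone level in the bond-forming step itself and is purely chemical. In exchange it accepts a less assured ring-forming step.

**Alternative 2:** The C6–O bond is cut by C–H functionalisation, back to the primary C12 carboxamide A4, which would be made from sclareolide A3. Forward, N-iodination and light give an amidyl radical that abstracts the 6β-hydrogen through a six-membered transition state. Oxidation at C6 and closure then give lactone A5, which is the same compound as 17.
- For: the chiral pool fixes C5, C9 and C10 absolutely, which is stronger than auxiliary control. Site and face at C6 follow from the 1,3-diaxial geometry, about as reliably as the hydride reduction used here, and the endgame from A5 is identical.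
- Against: A3 has one carbon too many in the C9 side chain and carries C12 as a methyl on an oxygenated C8. Reaching A4 needs a one-carbon degradation, dehydration, oxidation of that methyl to carboxyl level and the same α-face hydrogenation for the axial 8β-group, probably more than ten steps before the key step. A primary amide under oxidative N-halogenation can also rearrange with loss of C12 (Hofmann-type), and abstraction from the syn-axial C10 methyl competes.
- Comparison: the chosen route reaches 17 in four steps from the cycloadduct, with C6–O, C11 and C12 created together.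

**Alternative 3:** C7–C8 and C8–C9 are cut by a one-carbon ring contraction, back to the trans-hydrindanone A7, derived from the (S)-Hajos–Parrish ketone A6. Forward, a diazoacetic ester adds to the C9 ketone under a Lewis acid and C7 migrates, giving the enolised β-keto ester A8.
- For: the absolute configuration comes from a robust, scalable aldol cyclisation (stronger than the chosen key step). Migration of the methylene over the quaternary carbon is dependable, and the 6β-oxygen is in place before the expansion.
- Against: A8 lacks C11, so another C–C bond must be made at C9, the most hindered position. The resulting 8-ene diester then poses the same C8/C9 problem with a tetrasubstituted alkene. Making A7 needs geminal dimethylation, removal of the ring A carbonyl, a trans hydrindane fusion (which hydrindanones resist) and the 6β-silyloxy group. The route is long and linear.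
- Comparison: the chosen strategy forms ring B with both carboxyl carbons in one step, six steps from commercial materials.

Key step: step 6

Assumption: drimane numbering is used throughout (C11 on C9, C12 on C8), and sulfoxide 10 is defined as the antipode that gives (10S)-12. This sense is to be confirmed on 14 or 17 before scale-up.

## Route

Step 1
Reactants: 1 β-cyclocitral (2,6,6-trimethylcyclohex-1-ene-1-carbaldehyde)
Product: 2 1-(2,6,6-trimethylcyclohex-1-en-1-yl)ethan-1-ol (racemic)
Conditions: MeMgBr, THF, 0 °C; aq. NH4Cl
Reagents that add atoms: methylmagnesium bromide, C[Mg]Br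
Why: Grignard 1,2-addition to an aldehyde; the enal is twisted out of conjugation, so conjugate addition should not compete, and the carbinol centre is removed in step 2.

Step 2
Reactants: 2 1-(2,6,6-trimethylcyclohex-1-en-1-yl)ethan-1-ol
Product: 3 1-(2,6,6-trimethylcyclohex-1-en-1-yl)ethan-1-one
Conditions: Dess–Martin periodinane, NaHCO3, CH2Cl2, rt
Reagents that add atoms: none
Why: Dess–Martin oxidation of a hindered secondary allylic alcohol under buffered conditions that leave the tetrasubstituted alkene in place.

Step 3
Reactants: 3 1-(2,6,6-trimethylcyclohex-1-en-1-yl)ethan-1-one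
Product: 4 tert-butyldimethyl{[1-(2,6,6-trimethylcyclohex-1-en-1-yl)ethenyl]oxy}silane
Conditions: TBSOTf (1.2 equiv), Et3N (2 equiv), CH2Cl2, 0 °C
Reagents that add atoms: tert-butyldimethylsilyl trifluoromethanesulfonate, CC(C)(C)[Si](C)(C)OS(=O)(=O)C(F)(F)F
Why: Soft enolisation of a methyl ketone (silyl triflate, amine base); only the acetyl methyl should be deprotonated because the twisted enone gains nothing from γ-deprotonation, which gives the 2-silyloxydiene.

Step 4
Reactants: 5 menthyl 4-methylbenzenesulfinate (one antipode); 6 methyl acetate
Product: 8 methyl 2-(4-methylbenzenesulfinyl)acetate, via lithium 1-methoxyethenolate 7 (not isolated)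
Conditions: LiN(iPr)2 (2.1 equiv), 6 (2.1 equiv), THF, −78 °C; then 5, −78 to −30 °C; aq. NH4Cl
Reagents that add atoms: none
Why: Andersen sulfinylation; the ester enolate displaces the menthyloxy group at sulfur with inversion, so diastereomerically pure 5 should give 8 as a single antipode, and the second equivalent of enolate takes up the acidic proton of 8.

Step 5
Reactants: 8 methyl 2-(4-methylbenzenesulfinyl)acetate; 9 methyl glyoxylate
Product: 10 dimethyl (E)-2-(4-methylbenzenesulfinyl)but-2-enedioate (the 2-sulfinylmaleate with cis esters)
Conditions: piperidine (0.1 equiv), AcOH (0.1 equiv), 4 Å MS, CH2Cl2, 0 °C to rt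
Reagents that add atoms: none
Why: Knoevenagel condensation of an active methylene compound with a non-enolisable aldehyde; reversible amine addition lets the geometry settle with the new ester trans to the bulkier pyramidal sulfinyl group (maleate), and any fumarate isomer is removed by chromatography. Sulfur is not touched.

Step 6
Reactants: 4 tert-butyldimethyl{[1-(2,6,6-trimethylcyclohex-1-en-1-yl)ethenyl]oxy}silane; 10 dimethyl (E)-2-(4-methylbenzenesulfinyl)but-2-enedioate (the antipode that gives (10S)-12)
Product: 12 dimethyl (10S)-6-(tert-butyldimethylsilyloxy)drima-5,8-diene-11,12-dioate, via 8-sulfinyl cycloadduct 11 (not isolated)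
Conditions: ZnBr2 (1.5 equiv), ClCH2CH2Cl, −20 °C to rt; then NaHCO3, 70 °C
Reagents that add atoms: none
Why: This is a Lewis-acid-promoted normal-demand Diels–Alder reaction of a 2-silyloxydiene with a 2-sulfinylmaleate used as a chiral acetylenedicarboxylate equivalent, followed by thermal syn-elimination of the sulfenic acid, both known reaction types. ZnBr2 bridges the sulfinyl oxygen and the carbonyl oxygen of the ester on the same carbon of 10, which lowers the LUMO and holds the S–O bond anti to the C=C bond, so that the p-tolyl group covers one face and the diene adds to the face bearing the sulfur lone pair. The cycloaddition is concerted but asynchronous: the enol ether terminus C7 of 4 leads, and the tetrasubstituted terminus C10 is expected to take the CH carbon of 10, because a bond from C10 to the sulfinyl-bearing carbon would join two fully substituted centres. Ring B is closed by the [4+2] process itself, the two new σ bonds C7–C8 and C9–C10 forming suprafacially on diene and dienophile with the two esters endo. In 11 the sulfinyl group on C8 and H9 are cis, as in the maleate, so the five-centre syn-elimination gives the C8=C9 diester; the opposite orientation would put sulfur on C9 cis to H8 and end in the same diene. C10 is the only stereocentre that survives, and its configuration follows from three choices together, namely the dienophile face (chelated sulfoxide), endo over exo, and the orientation; with chelate control, endo addition and sulfur on C8 the sulfoxide antipode decides it. The step also needs the silyl enol ether to survive, which the solid NaHCO3 should secure against the sulfenic acid that is released.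

Step 7
Reactants: 12 dimethyl (10S)-6-(tert-butyldimethylsilyloxy)drima-5,8-diene-11,12-dioate
Product: 14 dimethyl (5S,9R,10S)-6-oxodrim-7-ene-11,12-dioate, via 6-oxodrim-8-ene diester 13 (not isolated)
Conditions: 1 M HCl, THF, 0 °C to rt; stopped when 13 is consumed
Reagents that add atoms: none
Why: Acid hydrolysis of the silyl enol ether protonates C5 on the α face, anti to the axial C10 and 4β methyl groups, and gives trans-fused 13. Acid-catalysed enolisation toward C7 and γ-protonation of the dienol at C9, axially and anti to the C10 methyl, then move the alkene into conjugation (β,γ- to α,β-unsaturated ketone isomerisation) and set the 9β-ester under kinetic control.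

Step 8
Reactants: 14 dimethyl (5S,9R,10S)-6-oxodrim-7-ene-11,12-dioate
Product: 15 dimethyl (5S,8S,9S,10S)-6-oxodrimane-11,12-dioate
Conditions: H2 (1 atm), 10% Pd/C, EtOAc, rt
Reagents that add atoms: none
Why: Heterogeneous hydrogenation of the trisubstituted, doubly activated C7=C8 alkene; the catalyst should bind the α face, away from the axial C10 methyl, so H8 arrives α and the C12 ester becomes 8β (axial).

Step 9
Reactants: 15 dimethyl (5S,8S,9S,10S)-6-oxodrimane-11,12-dioate
Product: 17 methyl (5S,6R,8S,9S,10S)-12-oxo-6,12-epoxydrimane-11-oate (the 12,6β-lactone), via 6β-hydroxy diester 16 (not isolated)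
Conditions: NaBH4, MeOH/THF, −10 to 0 °C; then PPTS (cat.), toluene, 60 °C
Reagents that add atoms: none
Why: Borohydride reduction of the ketone; hydride should attack C6 from the α face because the β face is closed by the syn-axial C10 methyl, 4β-methyl and C12 ester. The resulting 6β-oxygen closes onto the syn-axial C12 ester (lactonisation, 5-exo-trig) to the bridged γ-lactone.

Step 10
Reactants: 17 methyl (5S,6R,8S,9S,10S)-12-oxo-6,12-epoxydrimane-11-oate
Product: 19 diallyl (5S,6R,8S,9S,10S)-6-hydroxydrimane-11,12-dioate, via dipotassium hydroxy dicarboxylate 18 (not isolated)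
Conditions: KOH (8 equiv), MeOH/H2O (3:1), 75 °C; CO2 to pH 9, evaporate; allyl bromide (4 equiv), DMF, rt
Reagents that add atoms: potassium hydroxide, [K+].[OH-]; allyl bromide, C=CCBr
Why: Saponification opens the lactone and cleaves the C11 methyl ester while C8 is protected against epimerisation, first as a lactone bridgehead and then as the α-carbon of a carboxylate. SN2 O-alkylation of the dicarboxylate at the allyl carbon is insensitive to the crowding at C11 and C12 and gives the hydroxy diester without acidification, so the lactone should not re-form.

Step 11
Reactants: 20 (2E,4E)-hexa-2,4-dienal; 21 malonic acid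
Product: 22 (2E,4E,6E)-octa-2,4,6-trienoic acid
Conditions: pyridine, piperidine (cat.), 90 °C; aq. HCl
Reagents that add atoms: none
Why: Doebner–Knoevenagel condensation with decarboxylation, which forms the new alkene with E geometry and keeps the two existing E alkenes.

Step 12
Reactants: 22 (2E,4E,6E)-octa-2,4,6-trienoic acid
Product: 23 (2E,4E,6E)-octa-2,4,6-trienoyl chloride
Conditions: (COCl)2, DMF (cat.), CH2Cl2, 0 °C to rt; evaporate, use crude
Reagents that add atoms: oxalyl chloride, O=C(Cl)C(=O)Cl
Why: Acid chloride formation through the chloroiminium catalyst under conditions that should not isomerise the triene.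

Step 13
Reactants: 19 diallyl (5S,6R,8S,9S,10S)-6-hydroxydrimane-11,12-dioate; 23 (2E,4E,6E)-octa-2,4,6-trienoyl chloride
Product: 24 diallyl (5S,6R,8S,9S,10S)-6-[(2E,4E,6E)-octa-2,4,6-trienoyloxy]drimane-11,12-dioate
Conditions: pyridine, DMAP (0.2 equiv), CH2Cl2, 0 °C to rt
Reagents that add atoms: none
Why: Nucleophile-catalysed (DMAP) acylation of the hindered axial 6β-alcohol by an acid chloride; pyridine is too weak a base to form the alkoxide, so closure back to a lactone should be slow.

Step 14
Reactants: 24 diallyl (5S,6R,8S,9S,10S)-6-[(2E,4E,6E)-octa-2,4,6-trienoyloxy]drimane-11,12-dioate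
Product: 25 (5S,6R,8S,9S,10S)-6-[(2E,4E,6E)-octa-2,4,6-trienoyloxy]drimane-11,12-dioic acid (CNP0462207.1)
Conditions: Pd(PPh3)4 (5 mol %), morpholine (10 equiv), THF, rt; dilute citric acid work-up
Reagents that add atoms: none
Why: Tsuji–Trost-type deallylation; zerovalent palladium ionises both allyl esters to π-allyl complexes that morpholine captures, which frees the two acids under neutral conditions that should leave the trienoate, the C6 ester and the C8 centre untouched.

## Compound list

1 | β-cyclocitral (2,6,6-trimethylcyclohex-1-ene-1-carbaldehyde) | CC1=C(C=O)C(C)(C)CCC1 | starting material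
2 | 1-(2,6,6-trimethylcyclohex-1-en-1-yl)ethan-1-ol (racemic) | CC(O)C1=C(C)CCCC1(C)C | intermediate
3 | 1-(2,6,6-trimethylcyclohex-1-en-1-yl)ethan-1-one | CC(=O)C1=C(C)CCCC1(C)C | intermediate
4 | tert-butyldimethyl{[1-(2,6,6-trimethylcyclohex-1-en-1-yl)ethenyl]oxy}silane | C=C(O[Si](C)(C)C(C)(C)C)C1=C(C)CCCC1(C)C | intermediate
5 | menthyl 4-methylbenzenesulfinate (crystalline diastereomer; stereochemistry not shown here or at sulfur in 8, 10 and 11) | Cc1ccc(cc1)S(=O)OC1CC(C)CCC1C(C)C | starting material
6 | methyl acetate | COC(C)=O | starting material
7 | lithium 1-methoxyethenolate | C=C(OC)O[Li] | intermediate (not isolated)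
8 | methyl 2-(4-methylbenzenesulfinyl)acetate | COC(=O)CS(=O)c1ccc(C)cc1 | intermediate
9 | methyl glyoxylate (methyl 2-oxoacetate) | COC(=O)C=O | starting material
10 | dimethyl (E)-2-(4-methylbenzenesulfinyl)but-2-enedioate (2-sulfinylmaleate, esters cis) | COC(=O)/C=C(\C(=O)OC)S(=O)c1ccc(C)cc1 | intermediate
11 | dimethyl (8S,9R,10R)-6-(tert-butyldimethylsilyloxy)-8-(4-methylbenzenesulfinyl)drim-5-ene-11,12-dioate (endo adduct; C10 has the same geometry as in 12, the descriptor differs because C9 is still sp3) | COC(=O)[C@@H]1[C@@](C(=O)OC)(S(=O)c2ccc(C)cc2)CC(O[Si](C)(C)C(C)(C)C)=C2C(C)(C)CCC[C@]12C | intermediate (not isolated)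
12 | dimethyl (10S)-6-(tert-butyldimethylsilyloxy)drima-5,8-diene-11,12-dioate | COC(=O)C1=C(C(=O)OC)[C@@]2(C)CCCC(C)(C)C2=C(O[Si](C)(C)C(C)(C)C)C1 | intermediate
13 | dimethyl (5S,10S)-6-oxodrim-8-ene-11,12-dioate | COC(=O)C1=C(C(=O)OC)[C@@]2(C)CCCC(C)(C)[C@@H]2C(=O)C1 | intermediate (not isolated)
14 | dimethyl (5S,9R,10S)-6-oxodrim-7-ene-11,12-dioate (9β-ester) | O=C1C=C(C(=O)OC)[C@H](C(=O)OC)[C@@]2(C)CCCC(C)(C)[C@H]12 | intermediate
15 | dimethyl (5S,8S,9S,10S)-6-oxodrimane-11,12-dioate (8β,9β-diester) | O=C1C[C@H](C(=O)OC)[C@H](C(=O)OC)[C@@]2(C)CCCC(C)(C)[C@H]12 | intermediate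
16 | dimethyl (5S,6R,8S,9S,10S)-6-hydroxydrimane-11,12-dioate | O[C@@H]1C[C@H](C(=O)OC)[C@H](C(=O)OC)[C@@]2(C)CCCC(C)(C)[C@H]12 | intermediate (not isolated)
17 | methyl (5S,6R,8S,9S,10S)-12-oxo-6,12-epoxydrimane-11-oate (12,6β-lactone) | O=C3O[C@@H]1C[C@H]3[C@H](C(=O)OC)[C@@]2(C)CCCC(C)(C)[C@H]12 | intermediate
18 | dipotassium (5S,6R,8S,9S,10S)-6-hydroxydrimane-11,12-dioate | [K+].[K+].O[C@@H]1C[C@H](C(=O)[O-])[C@H](C(=O)[O-])[C@@]2(C)CCCC(C)(C)[C@H]12 | intermediate (not isolated)
19 | diallyl (5S,6R,8S,9S,10S)-6-hydroxydrimane-11,12-dioate | O[C@@H]1C[C@H](C(=O)OCC=C)[C@H](C(=O)OCC=C)[C@@]2(C)CCCC(C)(C)[C@H]12 | intermediate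
20 | (2E,4E)-hexa-2,4-dienal | C/C=C/C=C/C=O | starting material
21 | malonic acid | OC(=O)CC(=O)O | starting material
22 | (2E,4E,6E)-octa-2,4,6-trienoic acid | C/C=C/C=C/C=C/C(=O)O | intermediate
23 | (2E,4E,6E)-octa-2,4,6-trienoyl chloride | C/C=C/C=C/C=C/C(Cl)=O | intermediate
24 | diallyl (5S,6R,8S,9S,10S)-6-[(2E,4E,6E)-octa-2,4,6-trienoyloxy]drimane-11,12-dioate | C/C=C/C=C/C=C/C(=O)O[C@@H]1C[C@H](C(=O)OCC=C)[C@H](C(=O)OCC=C)[C@@]2(C)CCCC(C)(C)[C@H]12 | intermediate
25 | (5S,6R,8S,9S,10S)-6-[(2E,4E,6E)-octa-2,4,6-trienoyloxy]drimane-11,12-dioic acid (CNP0462207.1) | C/C=C/C=C/C=C/C(=O)O[C@@H]1C[C@H](C(=O)O)[C@H](C(=O)O)[C@@]2(C)CCCC(C)(C)[C@H]12 | target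

## Step count and least certain steps

Total: 14 steps. Longest linear sequence: 10 steps (1, 2, 3, 6, 7, 8, 9, 10, 13, 14).

**Step 6 (key step).**
- Risk: the cycloaddition may not occur. The diene is twisted, and its reactive s-cis form pushes the silyloxy group against the C4 methyls and the C10 methyl inward. Alternatively, a stepwise Mukaiyama–Michael addition may stop after the first bond because closing C9–C10 is too hindered.
- Risk: exo addition or the opposite orientation may compete and erode the induction.
- Fallback: setting out from 4, a thermal Diels–Alder reaction with the slim, linear dimethyl acetylenedicarboxylate (toluene, 110–130 °C, sealed tube) should give the racemic diene diester F1 directly. Preparative chromatography on an amylose carbamate chiral phase then separates 12 from its (10R) antipode F2, and the route is rejoined at 12. Steps 4 and 5 are then not needed.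

**Step 7.**
- Risk: loss of kinetic control at C9. Re-enolisation of 14 can leak to the 9α-ester, which is expected to be the more stable epimer while C7=C8 is in place, or the dienol may be protonated with poor face selectivity.
- Fallback: setting out from 13 (hydrolysis of 12 stopped early with HF·pyridine, THF, 0 °C), NaBH4 reduces C6 from the α face to the hydroxy ene diester F3. LiN(iPr)2 (2.2 equiv, THF, −78 °C) forms the alkoxide dienolate F4 by γ-deprotonation at C7, and AcOH at −78 °C protonates its α-carbon C9 anti to the C10 methyl to give the deconjugated 9β-ester F5. Hydrogenation (H2, Pd/C) then gives 16, which closes to 17, where the route is rejoined.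

**Step 5.**
- Risk: the condensation may settle on the wrong alkene geometry (fumarate-type), which cannot eliminate toward H9.
- Fallback: setting out from 5, the geometry is built by syn-addition instead. Dimethyl acetylenedicarboxylate is hydrostannylated (Bu3SnH, Pd(PPh3)4 as zerovalent palladium catalyst, THF) to the stannylmaleate F6. Iodine gives the iodomaleate F7 with retention, and iPrMgCl·LiCl at −78 °C gives the alkenylmagnesium reagent F8, which displaces the menthyloxy group of 5 (Andersen reaction) to give 10.

**Step 10.**
- Risk: the hindered C11 methyl ester may hydrolyse too slowly, so that prolonged hot hydroxide epimerises C9.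
- Fallback: setting out from 17, the methyl group is removed by SN2 attack at carbon (LiI, pyridine, reflux) to give the lactone acid F9. The lactone is then opened with KOH at rt, and the route is rejoined at 18.

**Step 13.**
- Risk: acylation of the 6β-alcohol, which is syn-axial to two methyl groups and an ester, may be so slow that 19 lactonises with loss of allyl alcohol.
- Fallback: setting out from 19, the small and very reactive bromoacetyl bromide (pyridine, CH2Cl2, −20 °C) should give the bromoacetate F10. Arbuzov reaction with P(OEt)3 gives the phosphonoacetate F11, and a Horner–Wadsworth–Emmons reaction with 20 (LiCl, DBU, MeCN) builds the trienoate on the molecule and rejoins the route at 24.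

## Further compounds

F1 | step 6 | racemic dimethyl 6-(tert-butyldimethylsilyloxy)drima-5,8-diene-11,12-dioate | COC(=O)C1=C(C(=O)OC)C2(C)CCCC(C)(C)C2=C(O[Si](C)(C)C(C)(C)C)C1
F2 | step 6 | dimethyl (10R)-6-(tert-butyldimethylsilyloxy)drima-5,8-diene-11,12-dioate | COC(=O)C1=C(C(=O)OC)[C@]2(C)CCCC(C)(C)C2=C(O[Si](C)(C)C(C)(C)C)C1
F3 | step 7 | dimethyl (5S,6R,10S)-6-hydroxydrim-8-ene-11,12-dioate | COC(=O)C1=C(C(=O)OC)[C@@]2(C)CCCC(C)(C)[C@@H]2[C@H](O)C1
F4 | step 7 | dilithium alkoxide dienolate of F3 (C6–OLi; C7=C8; C9=C11(OMe)OLi) | COC(O[Li])=C1C(C(=O)OC)=C[C@@H](O[Li])[C@H]2C(C)(C)CCC[C@]12C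
F5 | step 7 | dimethyl (5S,6R,9R,10S)-6-hydroxydrim-7-ene-11,12-dioate | O[C@@H]1C=C(C(=O)OC)[C@H](C(=O)OC)[C@@]2(C)CCCC(C)(C)[C@H]12
F6 | step 5 | dimethyl 2-(tributylstannyl)maleate | COC(=O)/C=C(\C(=O)OC)[Sn](CCCC)(CCCC)CCCC
F7 | step 5 | dimethyl 2-iodomaleate | COC(=O)/C=C(\C(=O)OC)I
F8 | step 5 | [1,2-bis(methoxycarbonyl)ethenyl]magnesium chloride (maleate geometry) | COC(=O)/C=C(\C(=O)OC)[Mg]Cl
F9 | step 10 | (5S,6R,8S,9S,10S)-12-oxo-6,12-epoxydrimane-11-oic acid | O=C3O[C@@H]1C[C@H]3[C@H](C(=O)O)[C@@]2(C)CCCC(C)(C)[C@H]12
F10 | step 13 | diallyl (5S,6R,8S,9S,10S)-6-(2-bromoacetoxy)drimane-11,12-dioate | BrCC(=O)O[C@@H]1C[C@H](C(=O)OCC=C)[C@H](C(=O)OCC=C)[C@@]2(C)CCCC(C)(C)[C@H]12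
F11 | step 13 | diallyl (5S,6R,8S,9S,10S)-6-[2-(diethoxyphosphoryl)acetoxy]drimane-11,12-dioate | CCOP(=O)(OCC)CC(=O)O[C@@H]1C[C@H](C(=O)OCC=C)[C@H](C(=O)OCC=C)[C@@]2(C)CCCC(C)(C)[C@H]12
A1 | alternative 1 | (2E,6E)-farnesyl diphosphate | CC(C)=CCC/C(C)=C/CC/C(C)=C/COP(=O)(O)OP(=O)(O)O
A2 | alternative 1 | drimenol (drim-7-en-11-ol) | C1C=C(C)[C@H](CO)[C@@]2(C)CCCC(C)(C)[C@H]12
A3 | alternative 2 | sclareolide | C1C[C@@]3(C)OC(=O)C[C@@H]3[C@@]2(C)CCCC(C)(C)[C@H]12
A4 | alternative 2 | methyl (5S,8S,9S,10S)-12-amino-12-oxodrimane-11-oate | C1C[C@H](C(N)=O)[C@H](C(=O)OC)[C@@]2(C)CCCC(C)(C)[C@H]12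
A5 | alternative 2 | (8β,9β)-drimane 12,6β-lactone 11-methyl ester | O=C3O[C@@H]1C[C@H]3[C@H](C(=O)OC)[C@@]2(C)CCCC(C)(C)[C@H]12
A6 | alternative 3 | (S)-Hajos–Parrish ketone | O=C1CCC2=CC(=O)CC[C@]12C
A7 | alternative 3 | trans-fused 3-(triethylsilyloxy)-4,4,7a-trimethyloctahydroinden-1-one (6β-silyloxy, drimane numbering) | O=C1C[C@@H](O[Si](CC)(CC)CC)[C@H]2C(C)(C)CCC[C@]12C
A8 | alternative 3 | ethyl 6β-(triethylsilyloxy)-9-hydroxy-11-nordrim-8-en-12-oate | OC1=C(C(=O)OCC)C[C@@H](O[Si](CC)(CC)CC)[C@H]2C(C)(C)CCC[C@]12C
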